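**Retrosynthetic overview**
1. Target 11 ⇐ enone 10: the last step is a substrate-controlled syn-dihydroxylation of the enone C=C. It forms two C–O bonds and sets the tertiary C1–OH and the C2–OH of the target.
2. 10 ⇐ triol enone 8: one-flask site-selective double O-benzoylation (the new step). It places benzoates on the primary oxygen and on the allylic O-4, and leaves O-5 free.
3. 8 ⇐ enone 6: Morita–Baylis–Hillman hydroxymethylation (the only C–C bond made) and acetonide hydrolysis.
4. 6 ⇐ (−)-quinic acid 1: acetonide lactone, NaBH4, NaIO4 (ring C=O), MsCl/Et3N. Quinic acid supplies the two cis C–O stereocentres (target C3, C4).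
5. Ring order: no carbocycle is built. The cyclohexane ring of quinic acid is carried through; only the temporary lactone and dioxolane rings are formed (step 1) and removed (steps 2 and 6).

Assumption: small atom-donating reagents (2,2-dimethoxypropane, formaldehyde, benzoyl chloride, oxidants) are treated as reagents and not numbered; compounds 6–10 use enone numbering (C1 = C=O).

**Route**

Step 1
Reactants: 1 (−)-quinic acid
Product: 2 3,4-O-isopropylidene-1,5-quinide
Conditions: Me2C(OMe)2, TsOH (cat.), acetone, reflux
Reagents that add atoms: 2,2-dimethoxypropane, COC(C)(C)OC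
Why: Acid-catalysed transketalisation closes the dioxolane on the only cis-vicinal diol (O3/O4) while the carboxyl lactonises onto the cis 5-OH (acetonide formation/lactonisation); no stereocentre changes.

Step 2
Reactants: 2 3,4-O-isopropylidene-1,5-quinide
Product: 3 1-(hydroxymethyl)-3,4-O-isopropylidenecyclohexane-1,3,4,5-tetrol
Conditions: NaBH4, EtOH, 0 °C to rt
Reagents that add atoms: none
Why: Borohydride reduction of the strained α-hydroxy γ-lactone (lactone hydride reduction) frees the 5-OH and creates the C1(OH)–CH2OH glycol needed for cleavage; no stereocentre changes.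

Step 3
Reactants: 3 1-(hydroxymethyl)-3,4-O-isopropylidenecyclohexane-1,3,4,5-tetrol
Product: 4 (3R,4S,5R)-3-hydroxy-4,5-(isopropylidenedioxy)cyclohexan-1-one
Conditions: NaIO4, H2O/pH 7 phosphate buffer, 0 °C to rt
Reagents that add atoms: none
Why: Malaprade glycol cleavage of the only 1,2-diol excises the exocyclic carbon as formaldehyde and turns C1 into the ring ketone at neutral pH, so the β-hydroxy ketone survives; the other three centres are untouched.

Step 4
Reactants: 4 (3R,4S,5R)-3-hydroxy-4,5-(isopropylidenedioxy)cyclohexan-1-one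
Product: 6 (4S,5R)-4,5-(isopropylidenedioxy)cyclohex-2-en-1-one, via mesylate 5 (not isolated)
Conditions: MsCl, Et3N, CH2Cl2, 0 °C to rt
Reagents that add atoms: methanesulfonyl chloride, CS(=O)(=O)Cl (its atoms are in intermediate 5 only and leave again in the elimination)
Why: Mesylation of the single free β-hydroxyl followed by E1cB elimination gives the conjugated enone; the acetonide oxygen is a much poorer leaving group, so the regiochemistry is unambiguous and the two acetonide centres are retained.

Step 5
Reactants: 6 (4S,5R)-4,5-(isopropylidenedioxy)cyclohex-2-en-1-one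
Product: 7 (4S,5R)-2-(hydroxymethyl)-4,5-(isopropylidenedioxy)cyclohex-2-en-1-one
Conditions: 37% aq. HCHO, imidazole (1 equiv), THF/1 M aq. NaHCO3, rt
Reagents that add atoms: formaldehyde, C=O
Why: Morita–Baylis–Hillman reaction: imidazole adds reversibly at C3, the enolate takes formaldehyde at C2 and the amine is expelled, installing the one missing carbon at the enone α-position; no stereocentre is created.

Step 6
Reactants: 7 (4S,5R)-2-(hydroxymethyl)-4,5-(isopropylidenedioxy)cyclohex-2-en-1-one
Product: 8 (4S,5R)-4,5-dihydroxy-2-(hydroxymethyl)cyclohex-2-en-1-one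
Conditions: TFA/H2O (9:1), 0 °C, 30 min, then evaporate (toluene azeotrope)
Reagents that add atoms: none
Why: Acid-catalysed acetonide hydrolysis releases the cis-diol; cold, short exposure avoids dehydration of the β-hydroxy enone, and the stereocentres are untouched.

Step 7
Reactants: 8 (4S,5R)-4,5-dihydroxy-2-(hydroxymethyl)cyclohex-2-en-1-one
Product: 10 (4S,5R)-4-(benzoyloxy)-2-[(benzoyloxy)methyl]-5-hydroxycyclohex-2-en-1-one, via primary monobenzoate 9 (not isolated)
Conditions: BzCl (1.05 equiv), 2,4,6-collidine, MeCN, −30 °C; then Ph2BOCH2CH2NH2 (10 mol %), iPr2NEt, BzCl (1.1 equiv), 0 °C to rt; aq. citric acid quench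
Reagents that add atoms: benzoyl chloride, O=C(Cl)c1ccccc1
Why: Proposed new method: a one-flask double benzoylation in which the primary allylic OH is acylated first under hindered-base control and the diarylborinic acid then binds the cis-4,5-diol as a tetracoordinate borinate. On the expected cyclohexenone half-chair, O-4 is pseudo-equatorial and allylic while O-5 is axial and β to the ketone, so O-4 is the more accessible and more nucleophilic borinate oxygen and takes the second benzoyl group, forming both ester C–O bonds and fixing the benzoate regiochemistry of the target without touching a stereocentre. The closest known reaction type is diarylborinic-acid-catalysed (and stannylene-mediated) equatorial-selective acylation of pyranoside cis-1,2-diols, which has not been shown on an enone-fused, base-sensitive cyclitol triol or run as a double benzoylation.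

Step 8
Reactants: 10 (4S,5R)-4-(benzoyloxy)-2-[(benzoyloxy)methyl]-5-hydroxycyclohex-2-en-1-one
Product: 11 CNP0127041.1, [(1S,2S,3R,4R)-3-(benzoyloxy)-1,2,4-trihydroxy-6-oxocyclohexyl]methyl benzoate
Conditions: OsO4 (5 mol %), NMO (1.3 equiv), citric acid (1 equiv), t-BuOH/H2O (1:1), rt
Reagents that add atoms: osmium tetroxide, O=[Os](=O)(=O)=O (delivers both oxygens); N-methylmorpholine N-oxide, C[N+]1([O-])CCOCC1, and water, O (restore the oxo ligands of osmium)
Why: Upjohn syn-dihydroxylation ([3+2] osmylation) occurs on the enone face anti to the allylic benzoate and the axial 5-OH (Kishi-type anti selectivity), which sets the tertiary carbinol (1S) and the adjacent secondary carbinol (2S) cis to each other and trans to the benzoate; the citric acid buffer keeps osmium turning over on the electron-poor alkene and suppresses benzoyl migration and β-elimination.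

**Compound list**
1 | (−)-quinic acid, (1S,3R,4S,5R)-1,3,4,5-tetrahydroxycyclohexane-1-carboxylic acid | OC(=O)[C@]1(O)C[C@@H](O)[C@@H](O)[C@H](O)C1 | starting material
2 | 3,4-O-isopropylidene-1,5-quinide (1,5-lactone 3,4-acetonide of 1, quinic acid numbering) | O=C2[C@]1(O)C[C@@H](OC3(C)C)[C@@H](O3)[C@H](O2)C1 | intermediate
3 | 1-(hydroxymethyl)-3,4-O-isopropylidenecyclohexane-1,3,4,5-tetrol (configuration of 1 retained) | OC[C@]1(O)C[C@@H](OC2(C)C)[C@@H](O2)[C@H](O)C1 | intermediate
4 | (3R,4S,5R)-3-hydroxy-4,5-(isopropylidenedioxy)cyclohexan-1-one | O=C1C[C@@H](OC2(C)C)[C@@H](O2)[C@H](O)C1 | intermediate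
5 | 3-O-methanesulfonate of 4, configuration unchanged (not isolated) | O=C1C[C@@H](OC2(C)C)[C@@H](O2)[C@H](OS(C)(=O)=O)C1 | intermediate
6 | (4S,5R)-4,5-(isopropylidenedioxy)cyclohex-2-en-1-one | O=C1C[C@@H](OC2(C)C)[C@@H](O2)C=C1 | intermediate
7 | (4S,5R)-2-(hydroxymethyl)-4,5-(isopropylidenedioxy)cyclohex-2-en-1-one | O=C1C[C@@H](OC2(C)C)[C@@H](O2)C=C1CO | intermediate
8 | (4S,5R)-4,5-dihydroxy-2-(hydroxymethyl)cyclohex-2-en-1-one | O=C1C[C@@H](O)[C@@H](O)C=C1CO | intermediate
9 | (4S,5R)-2-[(benzoyloxy)methyl]-4,5-dihydroxycyclohex-2-en-1-one (not isolated) | O=C1C[C@@H](O)[C@@H](O)C=C1COC(=O)c2ccccc2 | intermediate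
10 | (4S,5R)-4-(benzoyloxy)-2-[(benzoyloxy)methyl]-5-hydroxycyclohex-2-en-1-one | O=C1C[C@@H](O)[C@@H](OC(=O)c2ccccc2)C=C1COC(=O)c3ccccc3 | intermediate
11 | CNP0127041.1, [(1S,2S,3R,4R)-3-(benzoyloxy)-1,2,4-trihydroxy-6-oxocyclohexyl]methyl benzoate | O=C(OC[C@@]1(O)C(=O)C[C@@H](O)[C@@H](OC(=O)c2ccccc2)[C@@H]1O)c1ccccc1 | target

**Step count and risks**
Total steps: 8. Longest linear sequence: 8 steps (fully linear from 1).

Step 7 (the proposed new step). The risks are incomplete O-4/O-5 discrimination, over-benzoylation, and base-induced dehydration or aromatisation of the β-hydroxy enone. The fallback uses only known chemistry and changes the approach: site selection is postponed to the saturated chair and done through a stoichiometric tin acetal. It sets out from 7. Benzoylation of the primary alcohol (BzCl, pyridine, CH2Cl2, 0 °C) gives (4S,5R)-2-[(benzoyloxy)methyl]-4,5-(isopropylidenedioxy)cyclohex-2-en-1-one F2. Upjohn dihydroxylation of the acetonide-protected enone (OsO4 cat., NMO, acetone/H2O), anti to the dioxolane, gives [1,2-dihydroxy-3,4-(isopropylidenedioxy)-6-oxocyclohexyl]methyl benzoate F3 with all four centres as in 11. Aqueous TFA then gives [(1S,2S,3R,4R)-1,2,3,4-tetrahydroxy-6-oxocyclohexyl]methyl benzoate F4. Its dibutylstannylene acetal (Bu2SnO, MeOH, reflux; then BzCl, dioxane, rt) is benzoylated at the equatorial O-3 of the cis-3,4-diol; O-4 is axial in the chair that keeps CH2OBz equatorial. This comes back to the route at 11, bypassing 8–10.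

Step 5 (Morita–Baylis–Hillman). The risks are slow conversion and base-mediated β-alkoxide elimination or aromatisation of 6. The fallback replaces the amine-catalysed aldol by cross-coupling. It sets out from 6. α-Iodination (I2, pyridine/CH2Cl2, 0 °C to rt) gives (4S,5R)-2-iodo-4,5-(isopropylidenedioxy)cyclohex-2-en-1-one F1. Stille coupling with (tributylstannyl)methanol (Pd(PPh3)4, dioxane, 90 °C) comes back to the route at 7.

Step 8 (dihydroxylation). The risks are sluggish osmylation of the doubly deactivated trisubstituted enone, and benzoyl migration from O-4 to O-5 or β-elimination if forcing or basic conditions are needed. The fallback masks the β-hydroxyl so that stoichiometric, basic osmylation can be used. It sets out from 10. Silylation (TESOTf, 2,6-lutidine, CH2Cl2, −78 °C) gives (4S,5R)-4-(benzoyloxy)-2-[(benzoyloxy)methyl]-5-[(triethylsilyl)oxy]cyclohex-2-en-1-one F5. Osmylation (OsO4 1.1 equiv, pyridine; then aq. NaHSO3) from the face anti to the benzoate and the silyl ether gives the 4-O-triethylsilyl ether of 11 F6. HF·pyridine (THF, 0 °C) comes back to the route at 11.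

**Further compounds**
F1 | step 5 | (4S,5R)-2-iodo-4,5-(isopropylidenedioxy)cyclohex-2-en-1-one | O=C1C[C@@H](OC2(C)C)[C@@H](O2)C=C1I
F2 | step 7 | (4S,5R)-2-[(benzoyloxy)methyl]-4,5-(isopropylidenedioxy)cyclohex-2-en-1-one | O=C1C[C@@H](OC2(C)C)[C@@H](O2)C=C1COC(=O)c3ccccc3
F3 | step 7 | [1,2-dihydroxy-3,4-(isopropylidenedioxy)-6-oxocyclohexyl]methyl benzoate, all four centres as in 11 | O=C1C[C@@H](OC2(C)C)[C@@H](O2)[C@H](O)[C@@]1(O)COC(=O)c3ccccc3
F4 | step 7 | [(1S,2S,3R,4R)-1,2,3,4-tetrahydroxy-6-oxocyclohexyl]methyl benzoate | O=C1C[C@@H](O)[C@@H](O)[C@H](O)[C@@]1(O)COC(=O)c2ccccc2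
F5 | step 8 | (4S,5R)-4-(benzoyloxy)-2-[(benzoyloxy)methyl]-5-[(triethylsilyl)oxy]cyclohex-2-en-1-one | O=C1C[C@@H](O[Si](CC)(CC)CC)[C@@H](OC(=O)c2ccccc2)C=C1COC(=O)c3ccccc3
F6 | step 8 | 4-O-triethylsilyl ether of 11, configuration as in 11 | O=C1C[C@@H](O[Si](CC)(CC)CC)[C@@H](OC(=O)c2ccccc2)[C@H](O)[C@@]1(O)COC(=O)c3ccccc3
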